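Which product leads the flask at 15 d, and by what ratio, early and late?

- ratio of target to isomer of the product at 2.5 h
- ratio of target to isomer of the product at 15 d
- which of target and isomer of the product there is more of at 15 d

| flask | substrate | free catalyst | impurity | remark | time |
|---|---|---|---|---|---|
| noon | 0.025 M | 0.30 mM | 0.28 mM | run made earlier |  |
| dusk | 0.038 M | 0.30 mM | 0.28 mM | run made earlier |  |
| flask | 0.050 M | 0.30 mM | 0.28 mM |  | 15 d |

- noon (time / d: target / %, isomer of the product / %, substrate / %): 1.25: 3.2, 0, 59.1; 1.67: 7.3, 0, 56.1; 3.00: 10.5, 1.8, 47.9; 4.00: 9.8, 0.8, 41.8; 6.00: 12.5, 2.0, 34.2; 10.0: 17.8, 1.5, 21.8; 15.0: 20.5, 2.5, 13.1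
- dusk (time / d: target / %, isomer of the product / %, substrate / %): 2.00: 6.9, 1.3, 54.3; 4.00: 10.0, 1.4, 39.7; 6.00: 14.1, 1.8, 32.0; 8.00: 14.0, 1.8, 25.0; 10.0: 16.5, 0, 19.7; 12.0: 17.2, 1.0, 16.7; 15.0: 20.6, 1.3, 11.3

(standard deviation of a reading: 1 percentage point)



My reckoning:

1. Impurity and free catalyst are charged nearly equal. I assume that each impurity removes one free catalyst, so you compute just the small remainder. Catalyst charge minus impurity charge, over catalyst charge, is 6.67%, the surviving share.

2. From 6.00 d to 15.0 d, the noon and dusk runs gain on average 7.3 percentage points of target, while substrate averages 22.6%. So the pseudo-first-order constant for target is 0.0356 /d, which I assign to the surviving 6.67% of the catalyst charge.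

3. Noon and dusk end at 20.5% and 20.6% of target, so I carry these fractions over to the flask. Pooling their final readings gives a ratio of 10.8, with target ahead.

4. The weak link is step 1. Noon and dusk were charged alike with 0.30 mM of free catalyst and 0.28 mM of impurity, and they give no test of it. So the ratio in step 3 rests on readings, and the share of 6.67% is kept for a changed catalyst charge.

5. For 2.5 h I commit to no number: noon reads isomer at 0% at 1.25 d, within the scatter.

The forecast gives 4 at 2.5 h, 12 at 15 d, and target ahead, holding that isomer “forms early and then stops”.

The flask gives 287 at 2.5 h and 10.2 at 15 d, with target ahead: 19.0% against 1.86%.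

    free catalyst + impurity → spent catalyst (k = 1.40 /M/s)
    substrate ⇌ dormant form (K = 0.240, k = 1.50 × 10⁻⁵ /s)
    substrate + free catalyst → free catalyst + target (k = 0.0200 /M/s)
    substrate ⇌ other conformer (K = 0.820, k = 2.90 × 10⁻⁶ /s)
    free catalyst + other conformer → free catalyst + isomer of the product (k = 0.00690 /M/s)
    2 other conformer → self-condensation product (k = 4.10 × 10⁻⁴ /M/s)

In the flask, free catalyst stands at 6.67% of its charge at 15.0 d, beside the reckoned 6.67%, with impurity at 0%. Now take the neighbouring flask, charged with 7.5 × 10⁻⁴ M of free catalyst and otherwise unchanged. Its surviving share is 62.7%, and the constant scaled by surviving catalyst is 0.836 /d, a half-life of 0.829 d by this step alone. At 15.0 d that neighbouring flask holds free catalyst at 62.7%, substrate at 0.0182% and target at 84.2%.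

The earlier runs and the new flask come from a simulation with made-up constants; noise was put on by code.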